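Ring B, the hexasubstituted arene, is built as a cyclohexane-1,3-dione and aromatized late. Two C–C bonds are disconnected: the bond between the ring carbon that carries the lactone carbonyl and the ring carbon that carries the lactol carbon, and the bond from the acetoxymethyl-bearing ring carbon to its oxygenated neighbour on the depside-ester side. One Michael–Dieckmann operation forms both bonds and the ring from tert-butyl acetoacetate and methyl (E)-4,4-dimethoxybut-2-enoate. The carboxyl and aldehyde-level carbons are thus born adjacent at different oxidation levels, and the carbon between the two ring oxygens is the single nucleophilic site for the one-carbon unit. Ring A is added as haematommic acid; the diaryl ether is closed oxidatively.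

Key step: step 1

Assumption: the lactol carbon, the only stereocentre, equilibrates in solution through the open formyl acid, so the route makes the racemate and secures the (S) form only at the end, as a crystalline solid.
Assumption: the two key-step partners and methyl orsellinate are catalogue compounds.
Numbering used: ring B as the benzoate (C1 ester carbon-bearing, C2 OH, C3 one-carbon unit, C4 O, C5 H, C6 acetal-bearing); ring A primed (C1' carboxyl, C2' OH, C3' CHO, C4' OH, C6' CH3).

Step 1
Reactants: 1 tert-butyl acetoacetate; 2 methyl (E)-4,4-dimethoxybut-2-enoate
Product: 4 tert-butyl trans-6-(dimethoxymethyl)-2,4-dioxocyclohexane-1-carboxylate, via Michael adduct 3 (not isolated)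
Conditions: KOtBu (1.1 equiv), tBuOH, reflux; then AcOH (1.2 equiv), 10 °C
Reagents that add atoms: none
Why: The potassium enolate of 1 adds through its central carbon to the β-carbon of 2 (Michael addition), proton transfer then places the charge on the acetyl methyl carbon, which attacks the methyl ester and expels methoxide (Dieckmann/Claisen closure), and deprotonation of the resulting 1,3-dione drives the sequence. The closest known reaction is the acetoacetate–crotonate condensation that gives dihydroorsellinates. The ring closes 6-exo-trig. C1 and C6 form as the more stable trans pair by equilibration at the enolizable C1, but both centres vanish on aromatization and need no control. The step needs carbon rather than oxygen acylation (a dihydropyranone would form otherwise) and intact esters; reversible alkoxide conditions channel all adducts to the only product that forms a stabilized enolate, tert-butoxide in tert-butanol cannot scramble the tert-butyl ester, and exchange at the methyl ester still leads to the same dione.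

Step 2
Reactants: 4 tert-butyl trans-6-(dimethoxymethyl)-2,4-dioxocyclohexane-1-carboxylate
Product: 5 tert-butyl 3-[(dimethylamino)methylidene]-6-(dimethoxymethyl)-2,4-dioxocyclohexane-1-carboxylate
Conditions: Me2NCH(OMe)2 (1.2 equiv), CH2Cl2, 20 °C
Reagents that add atoms: N,N-dimethylformamide dimethyl acetal, COC(OC)N(C)C
Why: Enaminone formation: the enolized 1,3-dione condenses with the amide acetal only at C3, the single CH2 flanked by two carbonyls (C1 has one hydrogen and cannot form a methylidene), which fixes the future acetoxymethyl carbon between the two ring oxygens without added acid or base.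

Step 3
Reactants: 5 tert-butyl 3-[(dimethylamino)methylidene]-6-(dimethoxymethyl)-2,4-dioxocyclohexane-1-carboxylate
Product: 9 tert-butyl 3-formyl-2,4-dihydroxy-6-(dimethoxymethyl)benzoate, via C1 selenide 6 (not isolated), via selenoxide 7 (not isolated), via aminomethylene dienone 8 (not isolated)
Conditions: NaH (1.05 equiv), THF, 0 °C; PhSeCl (1.05 equiv), 0 °C; mCPBA (1.0 equiv), CH2Cl2, −78 °C; iPr2NH (2 equiv), −78 → 20 °C; aq. NaH2PO4 (pH 4.5), THF, 20 °C
Reagents that add atoms: water, O
Why: Selenoxide syn-elimination (Reich–Liotta dehydrogenation of β-dicarbonyl compounds): the thermodynamic enolate at C1 is selenenylated anti to the C6 substituent and thus syn to H6, oxidation and elimination give the C1=C6 alkene, enolization at C5 aromatizes the ring, and mild aqueous acid hydrolyses the vinylogous amide to the formyl group; the amine traps PhSeOH, and the acetal and tert-butyl ester never meet strong acid.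

Step 4
Reactants: 9 tert-butyl 3-formyl-2,4-dihydroxy-6-(dimethoxymethyl)benzoate
Product: 10 tert-butyl 2,4-dihydroxy-3-(hydroxymethyl)-6-(dimethoxymethyl)benzoate
Conditions: NaBH4 (1.0 equiv), THF/MeOH 4:1, 0 °C; NaH2PO4/Na2HPO4 buffer (pH 7)
Reagents that add atoms: none
Why: Borohydride reduction of the single aldehyde (ester and acetal are inert); low temperature and a neutral quench limit quinone-methide formation and over-reduction of the ortho-hydroxybenzyl alcohol, which is carried on without storage.

Step 5
Reactants: 10 tert-butyl 2,4-dihydroxy-3-(hydroxymethyl)-6-(dimethoxymethyl)benzoate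
Product: 11 tert-butyl 3-(acetoxymethyl)-2,4-dihydroxy-6-(dimethoxymethyl)benzoate
Conditions: vinyl acetate (3 equiv), Novozym 435 (immobilized Candida antarctica lipase B), MTBE, 30 °C
Reagents that add atoms: vinyl acetate, C=COC(C)=O
Why: Lipase-catalysed transesterification with an enol ester acylates primary aliphatic alcohols but not phenols, the neutral medium avoids quinone-methide chemistry of the ortho-hydroxybenzyl system, and tautomerization of the released vinyl alcohol makes the transfer irreversible.

Step 6
Reactants: 12 methyl orsellinate (methyl 2,4-dihydroxy-6-methylbenzoate)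
Product: 13 methyl haematommate (methyl 3-formyl-2,4-dihydroxy-6-methylbenzoate)
Conditions: Cl2CHOMe (1.2 equiv), TiCl4 (2.5 equiv), CH2Cl2, 0 °C; then 1 M HCl, ice
Reagents that add atoms: dichloromethyl methyl ether, COC(Cl)Cl; water, O
Why: Rieche formylation: the titanium phenoxide delivers the electrophile ortho to oxygen, and C3, flanked by both hydroxyls, is expected to be favoured over C5; any C5 isomer is removed by crystallization.

Step 7
Reactants: 13 methyl haematommate
Product: 14 haematommic acid (3-formyl-2,4-dihydroxy-6-methylbenzoic acid)
Conditions: conc. H2SO4, 20 °C; then ice–water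
Reagents that add atoms: water, O
Why: Acid hydrolysis of a 2,6-disubstituted benzoate through the acylium ion in concentrated H2SO4 (unimolecular acyl–oxygen cleavage, assisted by the para hydroxyl), which avoids the base that would attack the aldehyde and the heat that would decarboxylate the acid.

Step 8
Reactants: 11 tert-butyl 3-(acetoxymethyl)-2,4-dihydroxy-6-(dimethoxymethyl)benzoate; 14 haematommic acid
Product: 15 tert-butyl 3-(acetoxymethyl)-4-[(3-formyl-2,4-dihydroxy-6-methylbenzoyl)oxy]-2-hydroxy-6-(dimethoxymethyl)benzoate (depside)
Conditions: DCC (1.1 equiv), toluene, 20 °C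
Reagents that add atoms: none
Why: Carbodiimide depside esterification: in 11 only the C4 hydroxyl is free of chelation, the C2 hydroxyl being hydrogen-bonded to the ester carbonyl and flanked on both sides, and the hydroxyls of 14 are chelated to its formyl and carboxyl groups, so the acid needs no protection.

Step 9
Reactants: 15 depside
Product: 16 depsidone (galbinic acid with the lactol opened as CO2tBu on C1 and CH(OMe)2 on C6 of ring B; new bond from the 2'-oxygen of ring A to C5 of ring B)
Conditions: activated MnO2 (10 equiv), CHCl3, high dilution, 20 °C, dark
Reagents that add atoms: none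
Why: Oxidative phenol coupling of a depside to a depsidone on MnO2: the ring B hydroxyl, conjugated to one carbonyl only, is the most oxidizable phenol, its para carbon C5 is the only unsubstituted carbon of ring B, and bonding to the 2'-oxygen of ring A closes the seven-membered dioxepinone before tautomerization restores the arene; neutral conditions spare the acetate, acetal and ester.

Step 10
Reactants: 16 depsidone
Product: 18 racemic galbinic acid, via open formyl acid 17 (not isolated)
Conditions: TFA/H2O 9:1, 0 → 20 °C
Reagents that add atoms: water, O
Why: Acidolysis of the tert-butyl ester (loss of isobutene) and hydrolysis of the acetal give the ortho-formyl acid, which closes spontaneously to the five-membered lactol (ring–chain tautomerism); the lactol carbon forms without facial bias, hence as the racemate, and the aryl ester and the benzylic acetate on the electron-poor ring B should survive the brief exposure.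

Step 11
Reactants: 18 racemic galbinic acid
Product: 19 (S)-galbinic acid
Conditions: preparative chiral SFC (immobilized amylose tris(3,5-dimethylphenylcarbamate), CO2/MeCN, 0.1% HCO2H, 5 °C); (S) fraction crystallized at once from EtOAc/heptane, −20 °C; (R) fraction: cat. AcOH, acetone/H2O, 40 °C, recycled
Reagents that add atoms: none
Why: Resolution on a chiral stationary phase with racemization and recycling: in a cold, non-basic medium ring opening of the lactol should be slow enough for the enantiomers to be separated, the (S) configuration (to be assigned by X-ray diffraction) is then locked in the crystal, and the (R) fraction returns to the racemate through the achiral open formyl acid.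

Compound list
1 | tert-butyl acetoacetate | CC(=O)CC(=O)OC(C)(C)C | starting material
2 | methyl (E)-4,4-dimethoxybut-2-enoate | COC(=O)/C=C/C(OC)OC | starting material
3 | 1-tert-butyl 5-methyl 2-acetyl-3-(dimethoxymethyl)pentanedioate (Michael adduct, diastereomer mixture) | CC(=O)C(C(=O)OC(C)(C)C)C(CC(=O)OC)C(OC)OC | intermediate
4 | tert-butyl trans-6-(dimethoxymethyl)-2,4-dioxocyclohexane-1-carboxylate (racemate, one enantiomer drawn; largely enolized) | COC(OC)[C@@H]1CC(=O)CC(=O)[C@H]1C(=O)OC(C)(C)C | intermediate
5 | tert-butyl trans-3-[(dimethylamino)methylidene]-6-(dimethoxymethyl)-2,4-dioxocyclohexane-1-carboxylate (racemate) | COC(OC)[C@@H]1CC(=O)C(=CN(C)C)C(=O)[C@H]1C(=O)OC(C)(C)C | intermediate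
6 | C1 phenylselenide of 5 (Se trans to the C6 dimethoxymethyl group; racemate) | COC(OC)[C@@H]1CC(=O)C(=CN(C)C)C(=O)[C@]1([Se]c2ccccc2)C(=O)OC(C)(C)C | intermediate
7 | selenoxide of 6 | COC(OC)[C@@H]1CC(=O)C(=CN(C)C)C(=O)[C@]1([Se](=O)c2ccccc2)C(=O)OC(C)(C)C | intermediate
8 | tert-butyl 5-[(dimethylamino)methylidene]-4-hydroxy-2-(dimethoxymethyl)-6-oxocyclohexa-1,3-diene-1-carboxylate | CN(C)C=C1C(=O)C(C(=O)OC(C)(C)C)=C(C(OC)OC)C=C1O | intermediate
9 | tert-butyl 3-formyl-2,4-dihydroxy-6-(dimethoxymethyl)benzoate | COC(OC)c1cc(O)c(C=O)c(O)c1C(=O)OC(C)(C)C | intermediate
10 | tert-butyl 2,4-dihydroxy-3-(hydroxymethyl)-6-(dimethoxymethyl)benzoate | COC(OC)c1cc(O)c(CO)c(O)c1C(=O)OC(C)(C)C | intermediate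
11 | tert-butyl 3-(acetoxymethyl)-2,4-dihydroxy-6-(dimethoxymethyl)benzoate | COC(OC)c1cc(O)c(COC(C)=O)c(O)c1C(=O)OC(C)(C)C | intermediate
12 | methyl orsellinate | COC(=O)c1c(C)cc(O)cc1O | starting material
13 | methyl haematommate | COC(=O)c1c(C)cc(O)c(C=O)c1O | intermediate
14 | haematommic acid | Cc1cc(O)c(C=O)c(O)c1C(=O)O | intermediate
15 | depside: tert-butyl 3-(acetoxymethyl)-4-[(3-formyl-2,4-dihydroxy-6-methylbenzoyl)oxy]-2-hydroxy-6-(dimethoxymethyl)benzoate | COC(OC)c1cc(OC(=O)c2c(C)cc(O)c(C=O)c2O)c(COC(C)=O)c(O)c1C(=O)OC(C)(C)C | intermediate
16 | depsidone: tert-butyl ester, dimethyl acetal form of ring-opened galbinic acid | CC(=O)OCc1c(O)c(C(=O)OC(C)(C)C)c(C(OC)OC)c2c1OC(=O)c1c(C)cc(O)c(C=O)c1O2 | intermediate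
17 | open formyl acid form of galbinic acid | CC(=O)OCc1c(O)c(C(=O)O)c(C=O)c2c1OC(=O)c1c(C)cc(O)c(C=O)c1O2 | intermediate
18 | racemic galbinic acid | CC(=O)OCc1c(O)c2c(c3c1OC(=O)c1c(C)cc(O)c(C=O)c1O3)C(O)OC2=O | intermediate
19 | (S)-galbinic acid | CC(=O)OCc1c(O)c2c(c3c1OC(=O)c1c(C)cc(O)c(C=O)c1O3)[C@@H](O)OC2=O | target

Total step count: 11. Longest linear sequence: 9 steps (1, 2, 3, 4, 5, 8, 9, 10, 11); steps 6 and 7 make ring A separately.

Steps most likely to fail

Step 9. The phenoxy radicals may couple between molecules, or through C1' of ring A to a spiro lactone, or the product phenol may be oxidized further, so that little intramolecular O–C5 bonding results. The fallback replaces C–H oxidation by halogen-based ether synthesis. It sets out from 11: NIS (MeCN, 0 °C) iodinates C5, the only free ring carbon, to give tert-butyl 3-(acetoxymethyl)-2,4-dihydroxy-5-iodo-6-(dimethoxymethyl)benzoate F1. DCC esterification of its C4 hydroxyl with 14, as in step 8, gives the iodo depside F2. Cu2O (1 equiv) in pyridine at 100 °C (Ullmann ether synthesis through the copper phenoxide of the ring A 2'-hydroxyl, without free base) then closes the ether and comes back to the route at 16.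

Step 11. Ring–chain equilibration during chromatography or concentration may erode the enantiomeric purity before the solid forms. The fallback sets out from 18 and comes back at 19. It is attrition-enhanced deracemization (Viedma ripening): a slurry of 18 is ground with glass beads in EtOAc containing a trace of AcOH, which keeps the lactol equilibrating, and is seeded with (S) crystals. This works only if 18 crystallizes as a conglomerate. No new compound is made (F0).

Step 5. The lipase may not accept the doubly ortho-substituted benzylic alcohol, and 10 may meanwhile lose water to a quinone methide and oligomerize. The fallback sets out from 10 and comes back at 11. It uses that quinone methide productively: warming 10 in glacial AcOH with NaOAc (0.2 equiv) at 50 °C should give acetate capture at the benzylic carbon (thermal acetolysis of ortho-hydroxybenzyl alcohols), which leaves the phenols free. No new compound is made (F0).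

Further compounds
F1 | step 9 | tert-butyl 3-(acetoxymethyl)-2,4-dihydroxy-5-iodo-6-(dimethoxymethyl)benzoate | COC(OC)c1c(I)c(O)c(COC(C)=O)c(O)c1C(=O)OC(C)(C)C
F2 | step 9 | iodo depside (ester of the C4 hydroxyl of F1 with haematommic acid) | COC(OC)c1c(I)c(OC(=O)c2c(C)cc(O)c(C=O)c2O)c(COC(C)=O)c(O)c1C(=O)OC(C)(C)C
F0 | step 11 | none | none
F0 | step 5 | none | none
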